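**Retrosynthetic overview**

1. Target 29 is the C8 3,4,5-trimethoxybenzoate of a (1(10)Z)-4,5-epoxygermacr-1(10)-ene-6,8-diol. The C4–C5 oxirane is taken back to the allylic alcohol C4=C5–C6(OH) of macrocycle 28 (hydroxyl-directed, tartrate-matched epoxidation as the last step).
2. Key disconnection C3–C4: an intramolecular B-alkyl Suzuki–Miyaura coupling closes the ten-membered carbocycle, the only carbocycle, from the open chain 25 in one operation (hydroboration, then ring closure).
3. Enabling feature: C3 is a CH2 homoallylic to the (Z)-C1=C10 olefin, so it can be the terminus of a 1,3-diene. C4 is the methyl-bearing oxirane carbon, which one oxidation level lower is an sp2 carbon and can carry iodine. The (Z)-olefin and the syn-1,3-dioxygenated C6–C8 segment bend the chain toward closure.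
4. Chain 25: C8 ester; C9–C10 by copper-catalysed opening of a C8–C9 oxirane with a (Z)-dienyl Grignard reagent; C8 by 1,3-syn iodocarbonate cyclization from the C6 hydroxyl; C6/C7 by anti-selective asymmetric allylboration of (E)-3-iodobut-2-enal.
5. Order of ring formation: temporary 1,3-dioxan-2-one (step 5), temporary C8–C9 oxirane (step 6, opened in step 9), ten-membered carbocycle (step 11), C4–C5 oxirane (step 13).

Key step: step 11

Remark on the chemistry (assumption): germacrane numbering is used (C1=C10 olefin with C14 methyl, C4(C15 methyl)–C5 oxirane, C6–OH, C7–isopropyl, C8–O-aroyl). The target is read as 1(10)Z (ring carbons C2 and C9 cis), trans-oxirane, (4R,5R,6R,7S,8R).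

**Step 1**
Reactants: 1 1,1-diethoxybut-2-yne
Product: 3 (2E)-1,1-diethoxy-3-iodobut-2-ene, via alkenylzirconocene chloride 2 (not isolated)
Conditions: Cp2Zr(H)Cl (1.6 equiv), THF, rt → 50 °C; then I2, 0 °C
Reagents that add atoms: iodine, SMILES II
Why: Syn-hydrozirconation of the internal alkyne should place zirconium on the less hindered methyl-bearing carbon (the regioisomers equilibrate through the excess hydride reagent), and iodinolysis with retention should give the (E)-alkenyl iodide.

**Step 2**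
Reactants: 3 (2E)-1,1-diethoxy-3-iodobut-2-ene
Product: 4 (2E)-3-iodobut-2-enal
Conditions: HCl (1 M aq, cat.), THF, 0 °C; used directly as a solution
Reagents that add atoms: water, SMILES O
Why: Mild acid-catalysed acetal hydrolysis should unmask the enal without touching the alkenyl iodide, the (E)-geometry (iodine trans to the formyl group) being retained.

**Step 3**
Reactants: 4 (2E)-3-iodobut-2-enal, 5 (2E)-4-methylpent-2-ene
Product: 9 (3R,4R,5E)-6-iodo-3-(propan-2-yl)hepta-1,5-dien-4-ol, via allylpotassium 6 (not isolated), via allylbis(isopinocampheyl)borane 7 (not isolated), via borinate ester 8 (not isolated)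
Conditions: 5 (excess), KOt-Bu, n-BuLi, THF, −78 → −50 °C; (+)-Ipc2BOMe, −78 °C; BF3·OEt2; then 4, −78 °C; NaOH, H2O2, 0 °C → rt
Reagents that add atoms: none
Why: Brown-type allylboration: Schlosser-base metalation of the allylic methyl group of 5 gives the (E)-allylpotassium, whose B(Ipc)2 derivative should add to the enal through a chair Zimmerman–Traxler transition state, the (E)-γ-isopropyl group giving the anti C6/C7 relationship and the (−)-α-pinene-derived Ipc ligands selecting the aldehyde face that leads to the (3R,4R) isomer.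

**Step 4**
Reactants: 9 (3R,4R,5E)-6-iodo-3-(propan-2-yl)hepta-1,5-dien-4-ol
Product: 10 tert-butyl (3R,4R,5E)-6-iodo-3-(propan-2-yl)hepta-1,5-dien-4-yl carbonate
Conditions: Boc2O, DMAP (cat.), MeCN, rt
Reagents that add atoms: di-tert-butyl dicarbonate, SMILES CC(C)(C)OC(=O)OC(=O)OC(C)(C)C
Why: DMAP-catalysed acylation of the secondary alcohol should install the carbonate that serves as internal nucleophile in the next step; no stereocenter is touched.

**Step 5**
Reactants: 10 tert-butyl (3R,4R,5E)-6-iodo-3-(propan-2-yl)hepta-1,5-dien-4-yl carbonate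
Product: 11 (4S,5S,6R)-4-(iodomethyl)-6-[(1E)-2-iodoprop-1-en-1-yl]-5-(propan-2-yl)-1,3-dioxan-2-one
Conditions: IBr, PhMe, −85 °C
Reagents that add atoms: iodine monobromide, SMILES BrI
Why: Iodocarbonate cyclization (6-exo halocyclization with loss of the tert-butyl group): the carbonate carbonyl oxygen should open the iodonium ion of the terminal olefin through a chair transition state with the alkenyl, isopropyl and iodomethyl groups all equatorial, which sets C8 syn to the C6 oxygen and anti to the isopropyl group, while the iodine-bearing olefin is too electron-poor to compete.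

**Step 6**
Reactants: 11 (4S,5S,6R)-4-(iodomethyl)-6-[(1E)-2-iodoprop-1-en-1-yl]-5-(propan-2-yl)-1,3-dioxan-2-one
Product: 13 (2E,4R,5S)-2-iodo-6-methyl-5-[(2S)-oxiran-2-yl]hept-2-en-4-ol, via iodohydrin diol 12 (not isolated)
Conditions: K2CO3, MeOH, 0 °C → rt
Reagents that add atoms: none
Why: Methanolysis of the cyclic carbonate should free the C8 alkoxide, which displaces the neighbouring primary iodide (intramolecular Williamson reaction) to give the terminal oxirane with the C8 configuration unchanged.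

**Step 7**
Reactants: 13 (2E,4R,5S)-2-iodo-6-methyl-5-[(2S)-oxiran-2-yl]hept-2-en-4-ol
Product: 14 triethyl{[(2E,4R,5R)-2-iodo-6-methyl-5-[(2S)-oxiran-2-yl]hept-2-en-4-yl]oxy}silane
Conditions: Et3SiCl, imidazole, DMF, 0 °C → rt
Reagents that add atoms: chlorotriethylsilane, SMILES CC[Si](Cl)(CC)CC
Why: Standard silylation of the secondary allylic alcohol should protect C6–OH (the descriptor at C7 changes only by priority); the oxirane is stable to these conditions.

**Step 8**
Reactants: 15 prop-2-enal (acrolein), 16 ethyl(triphenyl)phosphonium iodide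
Product: 20 (3Z)-4-iodopenta-1,3-diene, via ethylidene ylide 17 (not isolated), via iodoethylphosphonium iodide 18 (not isolated), via iodoethylidene ylide 19 (not isolated)
Conditions: 16, n-BuLi, THF, 0 °C; I2, −78 °C; NaN(SiMe3)2, −78 → −20 °C; then 15, −78 °C; kept cold and dark as a pentane solution
Reagents that add atoms: iodine, SMILES II
Why: Stork–Zhao-type Wittig olefination with the α-iodo ylide made in the flask should give, under kinetic control of the non-stabilised ylide, the (Z)-alkenyl iodide with iodine cis to the vinyl group.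

**Step 9**
Reactants: 14 triethyl{[(2E,4R,5R)-2-iodo-6-methyl-5-[(2S)-oxiran-2-yl]hept-2-en-4-yl]oxy}silane, 20 (3Z)-4-iodopenta-1,3-diene
Product: 23 (3Z,6R,7R,8R,9E)-10-iodo-4-methyl-7-(propan-2-yl)-8-[(triethylsilyl)oxy]undeca-1,3,9-trien-6-ol, via dienyllithium 21 (not isolated), via dienylmagnesium bromide 22 (not isolated)
Conditions: 20, t-BuLi (2 equiv), Et2O, −78 °C; MgBr2·OEt2; then CuI (10 mol%), 14, THF, −40 → −15 °C
Reagents that add atoms: none
Why: Iodine–lithium exchange with retention, transmetalation to magnesium and copper-catalysed SN2 opening of the terminal oxirane at its CH2 carbon should join C9 to C10 with the (Z)-geometry carried over and C8 untouched, the hindered trisubstituted alkenyl iodide of 14 being expected to survive the Grignard/copper system at low temperature.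

**Step 10**
Reactants: 23 (3Z,6R,7R,8R,9E)-10-iodo-4-methyl-7-(propan-2-yl)-8-[(triethylsilyl)oxy]undeca-1,3,9-trien-6-ol, 24 3,4,5-trimethoxybenzoyl chloride
Product: 25 (3Z,6R,7R,8R,9E)-10-iodo-4-methyl-7-(propan-2-yl)-8-[(triethylsilyl)oxy]undeca-1,3,9-trien-6-yl 3,4,5-trimethoxybenzoate
Conditions: 24, Et3N, DMAP, CH2Cl2, 0 °C → rt
Reagents that add atoms: none
Why: DMAP-catalysed esterification of the hindered secondary alcohol with the acid chloride should give the C8 ester with retention, so that only deprotection and epoxidation remain after ring closure.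

**Step 11**
Reactants: 25 (3Z,6R,7R,8R,9E)-10-iodo-4-methyl-7-(propan-2-yl)-8-[(triethylsilyl)oxy]undeca-1,3,9-trien-6-yl 3,4,5-trimethoxybenzoate
Product: 27 (1(10)Z,4E,6S,7R,8R)-6-[(triethylsilyl)oxy]germacra-1(10),4-dien-8-yl 3,4,5-trimethoxybenzoate, via B-alkyl-9-BBN borane 26 (not isolated)
Conditions: 9-BBN (1.3 equiv), THF, 0 °C → rt; then syringe-pump addition to Pd(dppf)Cl2 (15 mol%), AsPh3, Cs2CO3, DMF/THF/H2O, 50 °C, final concentration ≤ 2 mM
Reagents that add atoms: none
Why: 9-BBN should hydroborate only the terminal vinyl group of the twisted (Z)-1,3-diene, with boron on the terminal carbon C3 (the trisubstituted olefins, the alkenyl iodide and the ester are inert); the B-alkyl borane 26 is then activated as its hydroxoborate, transmetalated to the alkenylpalladium iodide formed by oxidative addition of the C4–I bond to zerovalent palladium, and reductive elimination forms the C3–C4 bond (intramolecular B-alkyl Suzuki–Miyaura coupling). The closest known reaction type is the B-alkyl Suzuki–Miyaura macrocyclization of ω-alkenyl alkenyl iodides, used to close medium-sized and macrocyclic carbocycles that contain (E)-trisubstituted olefins. The ten-membered carbocycle is closed by C(sp3)–C(sp2) reductive elimination from an eleven-membered palladacycle, the new bond and both flanking olefins ending up inside the ring. No stereocenter is formed; the 4E geometry comes from the (E)-alkenyl iodide and the 1(10)Z geometry from the diene, both with retention, and the C6–C8 stereotriad is untouched. The step needs ring closure to outrun oligomerization and β-hydride elimination: slow addition at high dilution, the turn imposed by the (Z)-olefin and the syn-1,3-dioxygenated C6–C8 segment, and the wide-bite-angle dppf ligand with AsPh3 (fast reductive elimination) are expected to secure this.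

**Step 12**
Reactants: 27 (1(10)Z,4E,6S,7R,8R)-6-[(triethylsilyl)oxy]germacra-1(10),4-dien-8-yl 3,4,5-trimethoxybenzoate
Product: 28 (1(10)Z,4E,6S,7S,8R)-6-hydroxygermacra-1(10),4-dien-8-yl 3,4,5-trimethoxybenzoate
Conditions: HF·pyridine, pyridine, THF, 0 °C
Reagents that add atoms: none
Why: Fluoride-mediated cleavage of the triethylsilyl ether under buffered conditions should free the C6 hydroxyl without 1,3-acyl migration of the C8 ester or acid-induced transannular cyclization of the 1,5-diene.

**Step 13**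
Reactants: 28 (1(10)Z,4E,6S,7S,8R)-6-hydroxygermacra-1(10),4-dien-8-yl 3,4,5-trimethoxybenzoate
Product: 29 (1(10)Z,4R,5R,6R,7S,8R)-4,5-epoxy-6-hydroxygermacr-1(10)-en-8-yl 3,4,5-trimethoxybenzoate (target)
Conditions: Ti(OiPr)4 (1 equiv), D-(−)-diisopropyl tartrate (1.2 equiv), t-BuOOH, 4 Å MS, CH2Cl2, −20 °C
Reagents that add atoms: tert-butyl hydroperoxide, SMILES CC(C)(C)OO
Why: Katsuki–Sharpless epoxidation of the secondary allylic alcohol in its matched pairing with the D-(−)-tartrate: the titanium-bound C6 hydroxyl should direct oxygen only to C4=C5 (the C1=C10 olefin has no directing group), catalyst and substrate both favour the erythro epoxy alcohol because oxygen is delivered to the peripheral olefin face of the ring conformer that holds the C6–O bond near the olefin plane, and the (E)-geometry translates into the trans (4R,5R)-oxirane.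

**Compound list**

1 | 1,1-diethoxybut-2-yne | CCOC(OCC)C#CC | starting material
2 | chlorido[(1E)-3,3-diethoxy-1-methylprop-1-en-1-yl]bis(cyclopentadienyl)zirconium | CCOC(OCC)/C=C(C)/[Zr](Cl)(C1C=CC=C1)C1C=CC=C1 | intermediate (not isolated)
3 | (2E)-1,1-diethoxy-3-iodobut-2-ene | CCOC(OCC)/C=C(C)/I | intermediate
4 | (2E)-3-iodobut-2-enal | O=C/C=C(C)/I | intermediate
5 | (2E)-4-methylpent-2-ene | C/C=C/C(C)C | starting material
6 | [(2E)-4-methylpent-2-en-1-yl]potassium | [K]C/C=C/C(C)C | intermediate (not isolated)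
7 | [(2E)-4-methylpent-2-en-1-yl]bis(isopinocampheyl)borane, Ipc from (−)-α-pinene | CC(C)/C=C/CB([C@H]1C[C@H]2C[C@H](C2(C)C)[C@@H]1C)[C@H]1C[C@H]2C[C@H](C2(C)C)[C@@H]1C | intermediate (not isolated)
8 | bis(isopinocampheyl)borinate ester of 9 | C=C[C@@H](C(C)C)[C@@H](OB([C@H]1C[C@H]2C[C@H](C2(C)C)[C@@H]1C)[C@H]1C[C@H]2C[C@H](C2(C)C)[C@@H]1C)/C=C(C)/I | intermediate (not isolated)
9 | (3R,4R,5E)-6-iodo-3-(propan-2-yl)hepta-1,5-dien-4-ol | C=C[C@@H](C(C)C)[C@@H](O)/C=C(C)/I | intermediate
10 | tert-butyl (3R,4R,5E)-6-iodo-3-(propan-2-yl)hepta-1,5-dien-4-yl carbonate | C=C[C@@H](C(C)C)[C@@H](OC(=O)OC(C)(C)C)/C=C(C)/I | intermediate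
11 | (4S,5S,6R)-4-(iodomethyl)-6-[(1E)-2-iodoprop-1-en-1-yl]-5-(propan-2-yl)-1,3-dioxan-2-one | IC[C@H]1OC(=O)O[C@@H](/C=C(C)/I)[C@@H]1C(C)C | intermediate
12 | (2S,3S,4R,5E)-1,6-diiodo-3-(propan-2-yl)hept-5-ene-2,4-diol | IC[C@@H](O)[C@@H](C(C)C)[C@@H](O)/C=C(C)/I | intermediate (not isolated)
13 | (2E,4R,5S)-2-iodo-6-methyl-5-[(2S)-oxiran-2-yl]hept-2-en-4-ol | C1O[C@H]1[C@@H](C(C)C)[C@@H](O)/C=C(C)/I | intermediate
14 | triethyl{[(2E,4R,5R)-2-iodo-6-methyl-5-[(2S)-oxiran-2-yl]hept-2-en-4-yl]oxy}silane | C1O[C@H]1[C@@H](C(C)C)[C@@H](O[Si](CC)(CC)CC)/C=C(C)/I | intermediate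
15 | prop-2-enal (acrolein) | C=CC=O | starting material
16 | ethyl(triphenyl)phosphonium iodide | CC[P+](c1ccccc1)(c1ccccc1)c1ccccc1.[I-] | starting material
17 | ethylidene(triphenyl)phosphorane | CC=P(c1ccccc1)(c1ccccc1)c1ccccc1 | intermediate (not isolated)
18 | (1-iodoethyl)(triphenyl)phosphonium iodide | CC(I)[P+](c1ccccc1)(c1ccccc1)c1ccccc1.[I-] | intermediate (not isolated)
19 | (1-iodoethylidene)(triphenyl)phosphorane | CC(I)=P(c1ccccc1)(c1ccccc1)c1ccccc1 | intermediate (not isolated)
20 | (3Z)-4-iodopenta-1,3-diene | C=C/C=C(\I)C | intermediate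
21 | [(2E)-penta-2,4-dien-2-yl]lithium (lithium cis to the vinyl group) | C=C/C=C(\[Li])C | intermediate (not isolated)
22 | bromo[(2Z)-penta-2,4-dien-2-yl]magnesium (magnesium cis to the vinyl group) | C=C/C=C(\[Mg]Br)C | intermediate (not isolated)
23 | (3Z,6R,7R,8R,9E)-10-iodo-4-methyl-7-(propan-2-yl)-8-[(triethylsilyl)oxy]undeca-1,3,9-trien-6-ol | C=C/C=C(C)\C[C@@H](O)[C@@H](C(C)C)[C@@H](O[Si](CC)(CC)CC)/C=C(C)/I | intermediate
24 | 3,4,5-trimethoxybenzoyl chloride | COc1cc(C(Cl)=O)cc(OC)c1OC | starting material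
25 | (3Z,6R,7R,8R,9E)-10-iodo-4-methyl-7-(propan-2-yl)-8-[(triethylsilyl)oxy]undeca-1,3,9-trien-6-yl 3,4,5-trimethoxybenzoate | C=C/C=C(C)\C[C@@H](OC(=O)c1cc(OC)c(OC)c(OC)c1)[C@@H](C(C)C)[C@@H](O[Si](CC)(CC)CC)/C=C(C)/I | intermediate
26 | 9-alkyl-9-borabicyclo[3.3.1]nonane from hydroboration of 25 at the terminal carbon (C3) | C(C/C=C(C)\C[C@@H](OC(=O)c1cc(OC)c(OC)c(OC)c1)[C@@H](C(C)C)[C@@H](O[Si](CC)(CC)CC)/C=C(C)/I)B1C2CCCC1CCC2 | intermediate (not isolated)
27 | (1(10)Z,4E,6S,7R,8R)-6-[(triethylsilyl)oxy]germacra-1(10),4-dien-8-yl 3,4,5-trimethoxybenzoate | COc1cc(C(=O)O[C@@H]2C/C(C)=C\CC/C(C)=C/[C@H](O[Si](CC)(CC)CC)[C@@H]2C(C)C)cc(OC)c1OC | intermediate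
28 | (1(10)Z,4E,6S,7S,8R)-6-hydroxygermacra-1(10),4-dien-8-yl 3,4,5-trimethoxybenzoate | COc1cc(C(=O)O[C@@H]2C/C(C)=C\CC/C(C)=C/[C@H](O)[C@@H]2C(C)C)cc(OC)c1OC | intermediate
29 | (1(10)Z,4R,5R,6R,7S,8R)-4,5-epoxy-6-hydroxygermacr-1(10)-en-8-yl 3,4,5-trimethoxybenzoate | COc1cc(C(=O)O[C@@H]2C/C(C)=C\CC[C@@]3(C)O[C@@H]3[C@H](O)[C@@H]2C(C)C)cc(OC)c1OC | target

**Step count and risks**

Total: 13 steps. Longest linear sequence: 12 steps (steps 1–7 and 9–13; step 8 makes the dienyl iodide in a side branch).

Steps most likely to fail: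

Step 11 (ring closure). The process at risk is the competition between ring closure and intermolecular coupling to oligomers, together with β-hydride elimination or protodeboronation of the homoallylic borane before transmetalation. The fallback keeps the same bond but uses a different organometallic and a stepwise sequence. It sets out from 25. Hydroboration with 9-BBN and oxidation with NaBO3·4H2O would give the primary alcohol (3Z,6R,7R,8R,9E)-1-hydroxy-10-iodo-4-methyl-7-(propan-2-yl)-8-[(triethylsilyl)oxy]undeca-3,9-dien-6-yl 3,4,5-trimethoxybenzoate F1. I2, PPh3 and imidazole would give the primary iodide (3Z,6R,7R,8R,9E)-1,10-diiodo-4-methyl-7-(propan-2-yl)-8-[(triethylsilyl)oxy]undeca-3,9-dien-6-yl 3,4,5-trimethoxybenzoate F2. Zinc dust and LiCl in THF should insert only into the C(sp3)–I bond to give the C1 alkylzinc iodide of F2 F3. Pd(OAc)2 with SPhos under high dilution would then close the C3–C4 bond by intramolecular Negishi coupling and come back to the route at 27.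

Step 13 (epoxidation). The process at risk is oxygen delivery to the wrong olefin face, should the ring hold the C6 hydroxyl outside rather than near the C4=C5 plane (threo instead of erythro epoxy alcohol). The fallback moves the control of C6 to a ketone reduction. It sets out from 28. Mitsunobu inversion (4-nitrobenzoic acid, DIAD, PPh3) would give the C6-epimeric 4-nitrobenzoate of 28 F4. Selective methanolysis of this activated ester (K2CO3, MeOH, 0 °C) would give the C6-epimer of 28 F5. Hydroxyl-directed epoxidation with the threo preference then found (VO(acac)2, t-BuOOH) would place the oxirane on the required face and give the C6-epimer of 29 F6. Dess–Martin oxidation would give the (4R,5S)-4,5-epoxy-6-oxo ketone F7. Chelation-controlled, erythro-selective reduction with Zn(BH4)2 comes back to the route at 29.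

Step 9 (oxirane opening). The process at risk is iodine–metal exchange or coupling at the alkenyl iodide of 14 by the alkenylmetal reagent, and partial loss of the (Z)-geometry of the dienyl metal. The fallback builds the (Z)-olefin inside a lactone and uses no alkenylmetal. It sets out from 14. Opening with the lithium acetylide of ethyl propiolate (n-BuLi, BF3·OEt2, −78 °C; alkynyllithiums do not exchange with alkenyl iodides) would give ethyl (5R,6R,7R,8E)-5-hydroxy-9-iodo-6-(propan-2-yl)-7-[(triethylsilyl)oxy]dec-8-en-2-ynoate F8. Syn-selective conjugate addition of Me2CuLi at −78 °C and lactonization of the resulting (Z)-enoate would give (6R)-6-[(3R,4R,5E)-6-iodo-2-methyl-4-[(triethylsilyl)oxy]hept-5-en-3-yl]-4-methyl-5,6-dihydro-2H-pyran-2-one F9. i-Bu2AlH at −78 °C would give the corresponding lactol, the 5,6-dihydro-2H-pyran-2-ol F10. Wittig methylenation of its open (Z)-hydroxy-enal form with Ph3P=CH2 comes back to the route at 23.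

**Further compounds**

F1 | step 11 | (3Z,6R,7R,8R,9E)-1-hydroxy-10-iodo-4-methyl-7-(propan-2-yl)-8-[(triethylsilyl)oxy]undeca-3,9-dien-6-yl 3,4,5-trimethoxybenzoate | OCC/C=C(C)\C[C@@H](OC(=O)c1cc(OC)c(OC)c(OC)c1)[C@@H](C(C)C)[C@@H](O[Si](CC)(CC)CC)/C=C(C)/I
F2 | step 11 | (3Z,6R,7R,8R,9E)-1,10-diiodo-4-methyl-7-(propan-2-yl)-8-[(triethylsilyl)oxy]undeca-3,9-dien-6-yl 3,4,5-trimethoxybenzoate | ICC/C=C(C)\C[C@@H](OC(=O)c1cc(OC)c(OC)c(OC)c1)[C@@H](C(C)C)[C@@H](O[Si](CC)(CC)CC)/C=C(C)/I
F3 | step 11 | C1 alkylzinc iodide of F2 | I[Zn]CC/C=C(C)\C[C@@H](OC(=O)c1cc(OC)c(OC)c(OC)c1)[C@@H](C(C)C)[C@@H](O[Si](CC)(CC)CC)/C=C(C)/I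
F4 | step 13 | C6-epimeric 4-nitrobenzoate of 28 | COc1cc(C(=O)O[C@@H]2C/C(C)=C\CC/C(C)=C/[C@@H](OC(=O)c3ccc(cc3)[N+](=O)[O-])[C@@H]2C(C)C)cc(OC)c1OC
F5 | step 13 | C6-epimer of 28 | COc1cc(C(=O)O[C@@H]2C/C(C)=C\CC/C(C)=C/[C@@H](O)[C@@H]2C(C)C)cc(OC)c1OC
F6 | step 13 | C6-epimer of 29 | COc1cc(C(=O)O[C@@H]2C/C(C)=C\CC[C@@]3(C)O[C@@H]3[C@@H](O)[C@@H]2C(C)C)cc(OC)c1OC
F7 | step 13 | (1(10)Z,4R,5S)-4,5-epoxy-6-oxogermacr-1(10)-en-8-yl 3,4,5-trimethoxybenzoate | COc1cc(C(=O)O[C@@H]2C/C(C)=C\CC[C@@]3(C)O[C@@H]3C(=O)[C@@H]2C(C)C)cc(OC)c1OC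
F8 | step 9 | ethyl (5R,6R,7R,8E)-5-hydroxy-9-iodo-6-(propan-2-yl)-7-[(triethylsilyl)oxy]dec-8-en-2-ynoate | CCOC(=O)C#CC[C@@H](O)[C@@H](C(C)C)[C@@H](O[Si](CC)(CC)CC)/C=C(C)/I
F9 | step 9 | (6R)-6-[(3R,4R,5E)-6-iodo-2-methyl-4-[(triethylsilyl)oxy]hept-5-en-3-yl]-4-methyl-5,6-dihydro-2H-pyran-2-one | O=C1C=C(C)C[C@@H](O1)[C@@H](C(C)C)[C@@H](O[Si](CC)(CC)CC)/C=C(C)/I
F10 | step 9 | (6R)-6-[(3R,4R,5E)-6-iodo-2-methyl-4-[(triethylsilyl)oxy]hept-5-en-3-yl]-4-methyl-5,6-dihydro-2H-pyran-2-ol (anomeric mixture) | OC1C=C(C)C[C@@H](O1)[C@@H](C(C)C)[C@@H](O[Si](CC)(CC)CC)/C=C(C)/I
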